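**Plan** (ring locants: C1 the stereocentre, C2 the methylidene carbon, C3–C5 the three CH2, C6 the CMe2 carbon)
1. Retrosynthetic cuts, in order: the malonate ester C–O bond; the CH2–CH2 bond between the two chain olefins (allyl sulfone alkylation); C2=CH2 (ketone methylenation); the ring bond C4–C5; then C2–C3 (vinyl addition) and C1–C2 plus C5–C6 (keteniminium–olefin [2+2] on the terminal olefin of geranyl phenyl sulfone).
2. Forward: the four-membered ring C2–C1–C6–C5 is built first, a vinyl group brings C3 and C4, and a rhodium-catalysed ring expansion turns the 1-vinylcyclobutanol into the cyclohexanone; methylenation, attachment of the last five chain carbons through the sulfone, desulfonylation and malonylation follow.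
3. Enabling feature: C2 can be a ketone whose β-carbon is C4, and C5 is a CH2 on the quaternary C6, so the carbocycle is a cyclobutanol (C2, C1, C6, C5) plus two carbons; opening the strained C2–C5 bond puts a metal on C5, where it has no β-hydrogen and sits 6-endo to its own vinyl ketone.
4. Stereochemistry: C1 is set in the [2+2] step by the twofold-symmetric (2R,5R)-2,5-dimethylpyrrolidine auxiliary and is not touched afterwards; both E olefins are carried in from geranyl bromide and from an E-selective SeO2 oxidation; the sulfone deactivates the internal olefin, serves as coupling handle and is removed at the end.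

Key step: step 5

Assumption: the facial sense of the (2R,5R)-auxiliary towards this acyclic trisubstituted olefin is not secure; it is taken to deliver the (2S)-cyclobutanone, and the (2S,5S)-amide is used instead if the sense is the opposite.

**Step 1**
Reactants: 1 geranyl bromide
Product: 2 geranyl phenyl sulfone
Conditions: PhSO2Na, DMF, 20 °C
Reagents that add atoms: sodium benzenesulfinate, [Na+].[O-]S(=O)c1ccccc1
Why: SN2 displacement of the primary allylic bromide by the sulfur atom of the sulfinate (sulfinate S-alkylation) should give the allylic sulfone with the E olefin untouched.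

**Step 2**
Reactants: 3 (2R,5R)-2,5-dimethylpyrrolidine
Product: 4 1-[(2R,5R)-2,5-dimethylpyrrolidin-1-yl]ethan-1-one
Conditions: Ac2O, CH2Cl2, 0 to 20 °C
Reagents that add atoms: acetic anhydride, CC(=O)OC(C)=O
Why: N-acylation of the secondary amine by the anhydride is routine amide formation and leaves both stereocentres of the auxiliary untouched.

**Step 3**
Reactants: 2 geranyl phenyl sulfone; 4 1-[(2R,5R)-2,5-dimethylpyrrolidin-1-yl]ethan-1-one
Product: 7 (2S)-3,3-dimethyl-2-[(3E)-3-methyl-5-(phenylsulfonyl)pent-3-en-1-yl]cyclobutan-1-one, via keteniminium triflate 5 (not isolated), via cyclobutaniminium triflate 6 (not isolated)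
Conditions: Tf2O, 2,4,6-collidine, ClCH2CH2Cl, −15 to 80 °C; then aq NaHCO3, 80 °C
Reagents that add atoms: water, O
Why: In this keteniminium–olefin [2+2] cycloaddition the amide is dehydrated to the keteniminium salt 5, whose iminium carbon bonds to the less substituted carbon of the electron-rich terminal olefin while its CH2 closes onto the tertiary carbon (the olefin next to the sulfone is inductively deactivated), and the twofold-symmetric pyrrolidine shields one face so that the new stereocentre C1 is set as (S) before 6 is hydrolysed to the ketone.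

**Step 4**
Reactants: 7 (2S)-3,3-dimethyl-2-[(3E)-3-methyl-5-(phenylsulfonyl)pent-3-en-1-yl]cyclobutan-1-one
Product: 8 (2S)-1-ethenyl-3,3-dimethyl-2-[(3E)-3-methyl-5-(phenylsulfonyl)pent-3-en-1-yl]cyclobutan-1-ol (both C-1 epimers)
Conditions: CH2=CHMgBr, THF, −78 °C; then H2O
Reagents that add atoms: vinylmagnesium bromide, C=C[Mg]Br
Why: Grignard 1,2-addition to the strained cyclobutanone should outrun deprotonation of the allylic sulfone at −78 °C, and the new carbinol centre is formed as a mixture that does not matter because it becomes the carbonyl carbon in step 5.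

**Step 5**
Reactants: 8 (2S)-1-ethenyl-3,3-dimethyl-2-[(3E)-3-methyl-5-(phenylsulfonyl)pent-3-en-1-yl]cyclobutan-1-ol
Product: 9 (2S)-3,3-dimethyl-2-[(3E)-3-methyl-5-(phenylsulfonyl)pent-3-en-1-yl]cyclohexan-1-one
Conditions: [Rh(OH)(cod)]2 (2.5 mol %), rac-BINAP (6 mol %), toluene, 70 °C
Reagents that add atoms: none
Why: Proposed new method: the monovalent rhodium hydroxide exchanges with the tertiary alcohol, and the rhodium alkoxide undergoes strain-driven β-carbon elimination of the C2–C5 cyclobutane bond to give a vinyl ketone that carries a primary alkylrhodium at C5, which adds to the terminal carbon C4 of its own enone; protonolysis of the resulting rhodium enolate by the next molecule of 8 releases 9 and regenerates the alkoxide. The closest known reaction type is the rhodium-catalysed ring expansion of 1-allenylcyclobutanols to cyclohexenones by β-carbon elimination and intramolecular 1,4-addition, together with the rhodium-catalysed ring opening of tertiary cyclobutanols. The six-membered ring closes by a 6-endo-trig conjugate addition with the carbonyl carbon C2 inside the forming ring, the competing 5-exo attack at the α-carbon being electronically mismatched. No new stereocentre is formed: C1 is a spectator outside the cleaved bond, and the carbinol centre of 8 is erased, so both epimers converge on 9. The step needs cleavage of C2–C5 and not of C2–C1, which the substrate secures because C5 is the primary ring carbon whereas C1 is secondary and carries the side chain, and because the C5–rhodium intermediate has no β-hydrogen (C6 is quaternary) and can therefore only add to the enone or close back to the cyclobutanol.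

**Step 6**
Reactants: 9 (2S)-3,3-dimethyl-2-[(3E)-3-methyl-5-(phenylsulfonyl)pent-3-en-1-yl]cyclohexan-1-one
Product: 10 {[(2E)-5-[(1S)-2,2-dimethyl-6-methylidenecyclohexyl]-3-methylpent-2-en-1-yl]sulfonyl}benzene
Conditions: Zn, CH2Br2, TiCl4, THF, 0 to 20 °C
Reagents that add atoms: dibromomethane, BrCBr
Why: Takai–Lombardo methylenation with the non-basic geminal dizinc reagent converts hindered, enolizable ketones into methylidene compounds without epimerizing the α-stereocentre C1 or deprotonating the sulfone.

**Step 7**
Reactants: 11 3-methylbut-2-en-1-yl acetate (prenyl acetate)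
Product: 12 (2E)-4-hydroxy-3-methylbut-2-en-1-yl acetate
Conditions: SeO2 (10 mol %), t-BuOOH, salicylic acid (10 mol %), CH2Cl2, 20 °C
Reagents that add atoms: tert-butyl hydroperoxide, CC(C)(C)OO
Why: Riley-type catalytic SeO2 allylic oxidation proceeds by an ene reaction and a [2,3]-sigmatropic shift and hydroxylates the methyl group anti to the acetoxymethyl group, giving the (E)-allylic alcohol.

**Step 8**
Reactants: 12 (2E)-4-hydroxy-3-methylbut-2-en-1-yl acetate
Product: 13 (2E)-4-bromo-3-methylbut-2-en-1-yl acetate
Conditions: CBr4, PPh3, CH2Cl2, 0 °C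
Reagents that add atoms: tetrabromomethane, BrC(Br)(Br)Br
Why: In the Appel reaction bromide attacks the primary allylic alkoxyphosphonium ion by SN2, so the bromide should form without allylic transposition or loss of olefin geometry.

**Step 9**
Reactants: 10 {[(2E)-5-[(1S)-2,2-dimethyl-6-methylidenecyclohexyl]-3-methylpent-2-en-1-yl]sulfonyl}benzene; 13 (2E)-4-bromo-3-methylbut-2-en-1-yl acetate
Product: 15 (2E,6E)-9-[(1S)-2,2-dimethyl-6-methylidenecyclohexyl]-3,7-dimethyl-5-(phenylsulfonyl)nona-2,6-dien-1-yl acetate (both C-5 epimers), via α-lithio sulfone 14 (not isolated)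
Conditions: n-BuLi, THF, −78 °C; then 13, −78 to −20 °C
Reagents that add atoms: none
Why: Sulfone-carbanion alkylation: the allylic sulfone is lithiated at its α-carbon and alkylated there by the reactive primary allylic bromide faster than it attacks the acetate, which joins the last five chain carbons and creates a sulfone-bearing centre whose configuration is erased in step 10.

**Step 10**
Reactants: 15 (2E,6E)-9-[(1S)-2,2-dimethyl-6-methylidenecyclohexyl]-3,7-dimethyl-5-(phenylsulfonyl)nona-2,6-dien-1-yl acetate
Product: 17 (2E,6E)-9-[(1S)-2,2-dimethyl-6-methylidenecyclohexyl]-3,7-dimethylnona-2,6-dien-1-ol, via lithium alkoxide 16 (not isolated)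
Conditions: LiBHEt3, THF, 0 °C; then PdCl2(dppp) (5 mol %), 0 to 20 °C; then H2O
Reagents that add atoms: none
Why: LiBHEt3 first cleaves the acetate to the alkoxide 16, which zerovalent palladium cannot ionize, and the palladium-catalysed hydride desulfonylation of the allylic sulfone then passes through a π-allylpalladium intermediate that takes hydride at its less substituted terminus (the former sulfone carbon), so the trisubstituted E olefin should stay in place.

**Step 11**
Reactants: 17 (2E,6E)-9-[(1S)-2,2-dimethyl-6-methylidenecyclohexyl]-3,7-dimethylnona-2,6-dien-1-ol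
Product: 18 3-{[(2E,6E)-9-[(1S)-2,2-dimethyl-6-methylidenecyclohexyl]-3,7-dimethylnona-2,6-dien-1-yl]oxy}-3-oxopropanoic acid (CNP0184126.1)
Conditions: Meldrum's acid, toluene, 90 °C
Reagents that add atoms: Meldrum's acid (2,2-dimethyl-1,3-dioxane-4,6-dione), CC1(C)OC(=O)CC(=O)O1
Why: Alcoholysis of Meldrum's acid by the primary allylic alcohol opens the dioxanedione with loss of acetone and should give the malonic half ester directly, without base, strong acid or a protecting group.

**Compound list**
1 | geranyl bromide, (2E)-1-bromo-3,7-dimethylocta-2,6-diene | CC(C)=CCC/C(C)=C/CBr | starting material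
2 | geranyl phenyl sulfone, {[(2E)-3,7-dimethylocta-2,6-dien-1-yl]sulfonyl}benzene | CC(C)=CCC/C(C)=C/CS(=O)(=O)c1ccccc1 | intermediate
3 | (2R,5R)-2,5-dimethylpyrrolidine | C[C@@H]1CC[C@@H](C)N1 | starting material
4 | 1-[(2R,5R)-2,5-dimethylpyrrolidin-1-yl]ethan-1-one | C[C@@H]1CC[C@@H](C)N1C(C)=O | intermediate
5 | (2R,5R)-1-ethenylidene-2,5-dimethylpyrrolidin-1-ium trifluoromethanesulfonate (keteniminium triflate) | C[C@@H]1CC[C@@H](C)[N+]1=C=C.[O-]S(=O)(=O)C(F)(F)F | intermediate
6 | (2R,5R)-1-{(2S)-3,3-dimethyl-2-[(3E)-3-methyl-5-(phenylsulfonyl)pent-3-en-1-yl]cyclobutylidene}-2,5-dimethylpyrrolidin-1-ium trifluoromethanesulfonate | C[C@@H]1CC[C@@H](C)[N+]1=C1CC(C)(C)[C@@H]1CC/C(C)=C/CS(=O)(=O)c1ccccc1.[O-]S(=O)(=O)C(F)(F)F | intermediate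
7 | (2S)-3,3-dimethyl-2-[(3E)-3-methyl-5-(phenylsulfonyl)pent-3-en-1-yl]cyclobutan-1-one | O=C1CC(C)(C)[C@@H]1CC/C(C)=C/CS(=O)(=O)c1ccccc1 | intermediate
8 | (2S)-1-ethenyl-3,3-dimethyl-2-[(3E)-3-methyl-5-(phenylsulfonyl)pent-3-en-1-yl]cyclobutan-1-ol, both C-1 epimers | C=CC1(O)CC(C)(C)[C@@H]1CC/C(C)=C/CS(=O)(=O)c1ccccc1 | intermediate
9 | (2S)-3,3-dimethyl-2-[(3E)-3-methyl-5-(phenylsulfonyl)pent-3-en-1-yl]cyclohexan-1-one | O=C1CCCC(C)(C)[C@@H]1CC/C(C)=C/CS(=O)(=O)c1ccccc1 | intermediate
10 | {[(2E)-5-[(1S)-2,2-dimethyl-6-methylidenecyclohexyl]-3-methylpent-2-en-1-yl]sulfonyl}benzene | C=C1CCCC(C)(C)[C@@H]1CC/C(C)=C/CS(=O)(=O)c1ccccc1 | intermediate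
11 | 3-methylbut-2-en-1-yl acetate (prenyl acetate) | CC(C)=CCOC(C)=O | starting material
12 | (2E)-4-hydroxy-3-methylbut-2-en-1-yl acetate | CC(=O)OC/C=C(C)/CO | intermediate
13 | (2E)-4-bromo-3-methylbut-2-en-1-yl acetate | CC(=O)OC/C=C(C)/CBr | intermediate
14 | α-lithio derivative of 10, lithiated at the carbon that bears the sulfonyl group | C=C1CCCC(C)(C)[C@@H]1CC/C(C)=C/C([Li])S(=O)(=O)c1ccccc1 | intermediate
15 | (2E,6E)-9-[(1S)-2,2-dimethyl-6-methylidenecyclohexyl]-3,7-dimethyl-5-(phenylsulfonyl)nona-2,6-dien-1-yl acetate, both C-5 epimers | C=C1CCCC(C)(C)[C@@H]1CC/C(C)=C/C(C/C(C)=C/COC(C)=O)S(=O)(=O)c1ccccc1 | intermediate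
16 | lithium (2E,6E)-9-[(1S)-2,2-dimethyl-6-methylidenecyclohexyl]-3,7-dimethyl-5-(phenylsulfonyl)nona-2,6-dien-1-olate, both C-5 epimers | C=C1CCCC(C)(C)[C@@H]1CC/C(C)=C/C(C/C(C)=C/CO[Li])S(=O)(=O)c1ccccc1 | intermediate
17 | (2E,6E)-9-[(1S)-2,2-dimethyl-6-methylidenecyclohexyl]-3,7-dimethylnona-2,6-dien-1-ol | C=C1CCCC(C)(C)[C@@H]1CC/C(C)=C/CC/C(C)=C/CO | intermediate
18 | 3-{[(2E,6E)-9-[(1S)-2,2-dimethyl-6-methylidenecyclohexyl]-3,7-dimethylnona-2,6-dien-1-yl]oxy}-3-oxopropanoic acid | C=C1CCCC(C)(C)[C@@H]1CC/C(C)=C/CC/C(C)=C/COC(=O)CC(=O)O | target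

**Total step count:** 11. **Longest linear sequence:** 8 steps (1, 3, 4, 5, 6, 9, 10, 11).

**Steps most likely to fail**

1. Step 5 (bears the label "Proposed new method:"). What may go wrong: β-carbon elimination at the more substituted ring bond followed by β-hydride elimination; protonolysis of the alkylrhodium before it reaches the enone, which gives plain ring opening; intermolecular conjugate addition leading to oligomers. Fallback, setting out from 7 and coming back at 9: the two ring carbons are inserted one at a time by Lewis acid-promoted diazoalkane homologation (Tiffeneau–Demjanov-type ring enlargement) instead of by ring opening. Treatment of 7 with Me3SiCHN2 and BF3·OEt2 in CH2Cl2 at −78 °C should give, by migration of the less substituted α-carbon C5, the α-silyl cyclopentanone F1, which 1 M HCl in THF protodesilylates to the cyclopentanone F2. A second round on F2, in which the new CH2 again migrates in preference to the hindered C1, should give the α-silyl cyclohexanone F3 and, after the same protodesilylation, 9.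

2. Step 3. What may go wrong: weak facial discrimination by the auxiliary on an acyclic olefin; proton loss from the developing tertiary cation (ene-type acylation) instead of ring closure; self-condensation of the unsubstituted keteniminium ion. Fallback, setting out from 2 and coming back at 7: dichloroketene, generated from Cl3CCOCl with Zn–Cu couple in Et2O at 20 °C, adds to the same terminal olefin with the same regiochemistry to give the racemic dichlorocyclobutanone F4. Zn in AcOH at 60 °C removes both chlorines to give the racemic cyclobutanone F5, and preparative chromatography on a chiral stationary phase separates 7 from its (2R)-enantiomer F6.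

3. Step 11. What may go wrong: acid-promoted migration of the exocyclic double bond into the ring while the acidic half ester is heated; decarboxylation of the half ester. Fallback, setting out from 17 and coming back at 18: Steglich esterification of 17 with 3-oxo-3-[2-(trimethylsilyl)ethoxy]propanoic acid (DCC, DMAP, CH2Cl2, 0 °C) gives the mixed malonate F7. TBAF in THF at 0 °C cleaves the 2-(trimethylsilyl)ethyl ester by fluoride-induced fragmentation, and work-up at pH 4 gives 18 without heat or strong acid.

**Further compounds**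
F1 | step 5 | (2S)-3,3-dimethyl-2-[(3E)-3-methyl-5-(phenylsulfonyl)pent-3-en-1-yl]-5-(trimethylsilyl)cyclopentan-1-one | O=C1C([Si](C)(C)C)CC(C)(C)[C@@H]1CC/C(C)=C/CS(=O)(=O)c1ccccc1
F2 | step 5 | (2S)-3,3-dimethyl-2-[(3E)-3-methyl-5-(phenylsulfonyl)pent-3-en-1-yl]cyclopentan-1-one | O=C1CCC(C)(C)[C@@H]1CC/C(C)=C/CS(=O)(=O)c1ccccc1
F3 | step 5 | (2S)-3,3-dimethyl-2-[(3E)-3-methyl-5-(phenylsulfonyl)pent-3-en-1-yl]-6-(trimethylsilyl)cyclohexan-1-one | O=C1C([Si](C)(C)C)CCC(C)(C)[C@@H]1CC/C(C)=C/CS(=O)(=O)c1ccccc1
F4 | step 3 | rac-2,2-dichloro-3,3-dimethyl-4-[(3E)-3-methyl-5-(phenylsulfonyl)pent-3-en-1-yl]cyclobutan-1-one | O=C1C(Cl)(Cl)C(C)(C)C1CC/C(C)=C/CS(=O)(=O)c1ccccc1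
F5 | step 3 | rac-3,3-dimethyl-2-[(3E)-3-methyl-5-(phenylsulfonyl)pent-3-en-1-yl]cyclobutan-1-one | O=C1CC(C)(C)C1CC/C(C)=C/CS(=O)(=O)c1ccccc1
F6 | step 3 | (2R)-3,3-dimethyl-2-[(3E)-3-methyl-5-(phenylsulfonyl)pent-3-en-1-yl]cyclobutan-1-one | O=C1CC(C)(C)[C@H]1CC/C(C)=C/CS(=O)(=O)c1ccccc1
F7 | step 11 | (2E,6E)-9-[(1S)-2,2-dimethyl-6-methylidenecyclohexyl]-3,7-dimethylnona-2,6-dien-1-yl 2-(trimethylsilyl)ethyl propanedioate | C=C1CCCC(C)(C)[C@@H]1CC/C(C)=C/CC/C(C)=C/COC(=O)CC(=O)OCC[Si](C)(C)C
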